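## Structural features

The target is a (2S)-flavanone: ring C (O1, C2, C3, C4, C4a, C8a) is a dihydropyranone fused to a phloroglucinol-type ring A with free hydroxyls at C5 and C7, and it carries ring B at C2. Ring B is a 1,3,4,5-tetrasubstituted benzene whose 4'-methoxy group is flanked by a 3'-prenyl group and a 5'-[(E)-3-methylbuta-1,3-dienyl] group. C2 is the only stereocentre (O1 > C1' > C3 > H, S) and has no stereogenic neighbour, so its configuration must come from a reagent or catalyst. The C2–O1 bond is benzylic and β to the C4 carbonyl: base opens ring C to a 2'-hydroxychalcone and strong acid ionises C2, and either event racemises the compound. The conjugated diene (acid, electrophiles, dienophiles, heat) and the prenyl alkene (acid) are the other fragile sites, and the three ring A oxygens have to be told apart. The real difficulty is to create C2 enantioselectively under conditions neutral enough for ring C and mild enough for the diene. The key step uses the fact that C2 is bonded to both O1 and C1' of ring B: in an open-chain aryl benzyl ether its two C–H bonds are the most hydridic in the molecule, so a carbene generated at C3, next to the C4 carbonyl on ring A, can insert there and close ring C by forming C2–C3.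

## Logic of the disconnections

17 to 16: the two phenolic O–H bonds are traced back to O–Si bonds. Free phenols would trap a carbene by O–H insertion and would interfere with the enolate chemistry before it. The cut adds no skeletal simplicity but makes the carbene step possible. The forward step must remove both silyl groups without generating a phenoxide basic enough to open ring C.

16 to 15: the C2–C3 bond is cut, which opens ring C and removes the only stereocentre, so the precursor is achiral. The flavanone collapses to an aryl benzyl ether carrying a diazoacetyl group. The forward step must prefer the benzylic C–H bond over the ether oxygen lone pair, over the silyl ether oxygen and over three alkenes, and must select one of two enantiotopic hydrogens.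

15 to 13 through 14: the C3–N bond of the diazo group is cut, so the carbene carbon becomes the methyl carbon of an acetyl group. This carbon is already present in phloroacetophenone, which avoids an acid chloride and diazomethane. The forward step needs transient activation of a simple methyl ketone, supplied by the trifluoroacetyl group of 14, and clean enolisation of a ketone flanked by two ortho oxygens.

13 to 10 plus 12: the benzylic C–O bond (the future O1–C2 bond) is cut, dividing the molecule into a ring A half and a ring B half of similar size. The forward step must etherify a chelated phenol without a base that strips or transfers aryl silyl ethers and without harming the diene, so a redox condensation at the alcohol oxidation level is chosen. A route through the benzylic bromide and a carbonate base with a later second silylation was set aside as two steps longer and harder on the silyl ethers.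

12 to 11: two O–Si bonds are cut. The forward step relies on the difference between the two accessible hydroxyls and the one held by hydrogen bonding to the carbonyl, and must stop at the bis-silyl stage.

10 to 9: a benzylic C–H bond is cut, returning to the aldehyde. The formyl group is kept through the ring B construction because it blocks the para position during the sigmatropic step and makes the phenol acidic. The forward step needs only a 1,2-hydride reduction that ignores the alkenes.

9 to 6 plus 8: the sp2–sp2 bond between C5' and the diene is cut, so the whole diene arrives with its E geometry defined and only after all heated steps. The forward coupling must take place at an ortho-substituted bromide below the temperature at which the diene dimerises.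

8 to 7: the C–B bond is cut. The forward hydroboration must be syn, place boron at the terminal carbon and touch the alkyne, not the alkene.

6 to 5: the O–CH3 bond is cut. The same oxygen has just served as the anchor for C-prenylation, and the forward methylation faces a hindered but acidic phenol.

5 to 4: the aryl–CH2 bond of the prenyl group is cut in a retro-sigmatropic sense, moving the allyl unit back to oxygen in inverted form. This gives ortho C-prenylation with full regiocontrol because the other ortho position carries bromine and the para position the formyl group. The forward step needs heat without cyclisation of the ortho-prenylphenol.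

4 to 3 plus 2: the O–C bond to the tertiary carbon is cut. The forward O-allylation must deliver the branched ether and must not equilibrate to the linear prenyl ether.

2 to 1: the carbonate C–O bond is cut, leading to the commercial tertiary allylic alcohol. The forward acylation of a hindered alcohol needs prior deprotonation.

## Other disconnections considered

Alternative 1: The cut is the C3–C4 bond. An N-heterocyclic carbene would add to the ring A aldehyde of A1, the acyl anion equivalent so formed would displace the primary toluenesulfonate in a 6-exo-tet closure, and release of the carbene would give A2. Two allyl ethers would then be removed with Pd(PPh3)4 and a soft nucleophile.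
- In favour: C2 is fixed before ring closure and is not a reacting centre. The step needs no metal, no diazo compound and no sulfonyl azide, which makes it the safer plan on that point. It cannot cyclopropanate the diene or prenyl group, a second point where it is better. The final unmasking is as mild as buffered fluoride (equal).
- Against: the aldehyde sits between two ortho oxygens on a very electron-rich ring, so formation of the Breslow intermediate should be slow. The amine base that liberates the carbene can eliminate toluenesulfonate across C2–C3 and can open A2 by retro-oxa-Michael reaction, both at the expense of C2. A1 is (R) by the sequence rules although its spatial arrangement is that of (S)-A2, which invites planning errors.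
- Comparison: building A1 needs a ring B glycol of defined configuration (made before the prenyl and diene alkenes exist, since they would compete in a dihydroxylation), a selective sulfonylation and an aryl ether bond to a secondary benzylic carbon. The chosen plan makes ring and stereocentre in one step from an achiral precursor and should be three to four steps shorter.

Alternative 2: The cut is the C4–C4a bond. Acid A3 would be converted to its chloride A4, which would acylate the ring A carbon ortho to the ether oxygen to give A5. Suzuki coupling of A5 with 8 and removal of two allyl groups would follow.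
- In favour: ring A is a phloroglucinol triether with two equivalent ortho positions, so the ring closure is fast and regiochemically unambiguous; as a ring-forming event it is more predictable than a carbene insertion. The diene is introduced only after the electrophilic step, so the most fragile group is absent from the key step, which is better than the chosen plan. Compounds 6 and 8 of the present route could be reused.
- Against: A4 has an aryloxy leaving group on a benzylic carbon stabilised by a para-methoxy group. AlCl3, SnCl4 or the HCl released can ionise that C–O bond (racemisation) or cause β-elimination to a cinnamoyl derivative. The prenyl alkene is exposed to acylium ion and HCl, and allyl aryl ethers can be cleaved or rearranged by the Lewis acid. Making A3 requires an ether bond at an electron-rich secondary benzylic carbon with clean inversion, or an asymmetric oxa-Michael addition, both prone to erosion.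
- Comparison: C2 is exposed to ionising conditions twice, whereas the chosen plan creates it under neutral conditions. Two further steps follow the ring closure against one.

Alternative 3: The cut is the O1–C8a bond. The alkoxide of the ring B carbinol of the anti-diol A6 would couple with the aryl triflate under a zerovalent palladium catalyst (Buchwald–Hartwig etherification) to give A7. The C4 carbinol would then be oxidised and the methoxymethyl ethers removed with acid.
- In favour: no bond to C2 is made or broken, so a configuration set by reliable asymmetric carbonyl chemistry is carried through with retention. This is the most secure handling of C2 of the four plans and better than the chosen one, whose enantiomeric purity rests on a catalyst telling two hydrogens apart. The second hydroxyl cannot compete because it would close a four-membered ring, and no carbene is involved.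
- Against: the palladium alkoxide of a secondary benzylic alcohol is prone to β-hydride elimination. The triflate lies on an electron-rich ring beside an ortho substituent, which slows oxidative addition and leaves time for base to cleave the S–O bond. The diene can bind zerovalent palladium. A6 holds a second stereocentre that is made only to be oxidised away. Acidic removal of the methoxymethyl groups endangers the diene, the prenyl group and C2.
- Comparison: A6 needs three differentiated ring A oxygens and a three-carbon chain built by aldol and reduction chemistry, and two steps follow ring closure. This is the longest plan.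

Key step: step 11

Assumption: the sense of induction of the dirhodium catalyst cannot be derived from the structure alone; the route is written for whichever antipode of Rh2(PTTL)4 favours the (2S) product; 2,4,6-trihydroxyacetophenone is used dried.

Step 1
Reactants: 1 2-methylbut-3-en-2-ol
Product: 2 tert-butyl 2-methylbut-3-en-2-yl carbonate
Conditions: n-BuLi, THF, −78 °C to 0 °C; Boc2O, 0 °C to rt
Reagents that add atoms: di-tert-butyl dicarbonate, CC(C)(C)OC(=O)OC(=O)OC(C)(C)C
Why: O-acylation of a lithium alkoxide; the tertiary alcohol is too hindered for amine-catalysed acylation, so it is deprotonated first and then attacks the dicarbonate to give the mixed carbonate.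

Step 2
Reactants: 3 3-bromo-4-hydroxybenzaldehyde; 2 tert-butyl 2-methylbut-3-en-2-yl carbonate
Product: 4 3-bromo-4-[(2-methylbut-3-en-2-yl)oxy]benzaldehyde
Conditions: Pd(PPh3)4 (3 mol%), 4 Å MS, THF, 0 °C
Reagents that add atoms: none
Why: Tsuji–Trost O-allylation: zerovalent palladium ionises the carbonate to a 1,1-dimethyl-π-allyl complex and tert-butoxide, which deprotonates the acidic phenol, and the phenoxide attacks the more substituted allyl terminus under kinetic control. Low temperature and early quench should keep the tertiary ether from re-ionising to the linear prenyl ether, and oxidative addition into the aryl bromide is too slow at 0 °C to interfere.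

Step 3
Reactants: 4 3-bromo-4-[(2-methylbut-3-en-2-yl)oxy]benzaldehyde
Product: 5 3-bromo-4-hydroxy-5-(3-methylbut-2-en-1-yl)benzaldehyde
Conditions: PhNEt2, 150 °C
Reagents that add atoms: none
Why: Aromatic Claisen rearrangement: the [3,3] shift transfers the inverted allyl unit to the only free ortho carbon and tautomerisation restores the phenol, so the 1,1-dimethylallyl ether becomes a C-prenyl group. Bromine blocks the other ortho position, the formyl group blocks the para position, and the basic solvent suppresses acid-catalysed chroman formation.

Step 4
Reactants: 5 3-bromo-4-hydroxy-5-(3-methylbut-2-en-1-yl)benzaldehyde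
Product: 6 3-bromo-4-methoxy-5-(3-methylbut-2-en-1-yl)benzaldehyde
Conditions: MeI, K2CO3, acetone, 40 °C
Reagents that add atoms: iodomethane, CI
Why: Williamson ether synthesis on an acidic phenol whose phenoxide is small enough to be methylated despite two ortho substituents; capping the oxygen also removes the nucleophile that could cyclise onto the prenyl group.

Step 5
Reactants: 7 2-methylbut-1-en-3-yne
Product: 8 4,4,5,5-tetramethyl-2-[(1E)-3-methylbuta-1,3-dien-1-yl]-1,3,2-dioxaborolane
Conditions: pinacolborane, Cp2Zr(H)Cl (5 mol%), Et3N (10 mol%), CH2Cl2, rt, sealed vessel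
Reagents that add atoms: pinacolborane, CC1(C)OBOC1(C)C
Why: Zirconium-catalysed hydroboration of a terminal alkyne: syn addition with boron at the terminal carbon gives the E alkenyl boronate, and the 1,1-disubstituted alkene is left alone because hydrozirconation of the alkyne is much faster.

Step 6
Reactants: 6 3-bromo-4-methoxy-5-(3-methylbut-2-en-1-yl)benzaldehyde; 8 4,4,5,5-tetramethyl-2-[(1E)-3-methylbuta-1,3-dien-1-yl]-1,3,2-dioxaborolane
Product: 9 4-methoxy-3-[(1E)-3-methylbuta-1,3-dien-1-yl]-5-(3-methylbut-2-en-1-yl)benzaldehyde
Conditions: Pd(dppf)Cl2 (3 mol%), K2CO3, 1,4-dioxane/H2O, 70 °C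
Reagents that add atoms: none
Why: Suzuki–Miyaura coupling; the alkenyl group is transferred with retention of the E geometry, and the moderate temperature should spare the diene from thermal dimerisation.

Step 7
Reactants: 9 4-methoxy-3-[(1E)-3-methylbuta-1,3-dien-1-yl]-5-(3-methylbut-2-en-1-yl)benzaldehyde
Product: 10 {4-methoxy-3-[(1E)-3-methylbuta-1,3-dien-1-yl]-5-(3-methylbut-2-en-1-yl)phenyl}methanol
Conditions: NaBH4, MeOH, 0 °C
Reagents that add atoms: none
Why: Hydride 1,2-reduction of an aryl aldehyde; neither alkene unit is conjugated to the carbonyl, so both are untouched.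

Step 8
Reactants: 11 1-(2,4,6-trihydroxyphenyl)ethanone
Product: 12 1-[2-hydroxy-4,6-bis(triisopropylsilyloxy)phenyl]ethanone
Conditions: TIPSCl (2.1 equiv), imidazole, DMF, 0 °C to rt
Reagents that add atoms: triisopropylsilyl chloride, CC(C)[Si](Cl)(C(C)C)C(C)C
Why: Imidazole-mediated silylation of phenols: the para hydroxyl and one ortho hydroxyl react, after which the remaining ortho hydroxyl is locked in a hydrogen bond to the carbonyl and is not silylated by the bulky chloride.

Step 9
Reactants: 10 {4-methoxy-3-[(1E)-3-methylbuta-1,3-dien-1-yl]-5-(3-methylbut-2-en-1-yl)phenyl}methanol; 12 1-[2-hydroxy-4,6-bis(triisopropylsilyloxy)phenyl]ethanone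
Product: 13 1-[2-({4-methoxy-3-[(1E)-3-methylbuta-1,3-dien-1-yl]-5-(3-methylbut-2-en-1-yl)phenyl}methoxy)-4,6-bis(triisopropylsilyloxy)phenyl]ethanone
Conditions: PPh3, DIAD (added last, dropwise), THF, 0 °C to rt
Reagents that add atoms: none
Why: Mitsunobu etherification: the primary benzylic alcohol is activated as its alkoxyphosphonium ion and displaced by the phenoxide of the chelated but sufficiently acidic phenol. The medium is neutral, so the aryl silyl ethers should neither cleave nor migrate, and adding the azodicarboxylate last keeps its free concentration too low for cycloaddition to the diene.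

Step 10
Reactants: 13 1-[2-({4-methoxy-3-[(1E)-3-methylbuta-1,3-dien-1-yl]-5-(3-methylbut-2-en-1-yl)phenyl}methoxy)-4,6-bis(triisopropylsilyloxy)phenyl]ethanone
Product: 15 2-diazo-1-[2-({4-methoxy-3-[(1E)-3-methylbuta-1,3-dien-1-yl]-5-(3-methylbut-2-en-1-yl)phenyl}methoxy)-4,6-bis(triisopropylsilyloxy)phenyl]ethanone, via trifluoroacetyl diketone 14 (not isolated)
Conditions: LiN(SiMe3)2, THF, −78 °C; CF3CO2CH2CF3; aq NH4Cl; then p-ABSA, Et3N, H2O (1 equiv), MeCN, rt
Reagents that add atoms: 4-acetamidobenzenesulfonyl azide, CC(=O)Nc1ccc(cc1)S(=O)(=O)N=[N+]=[N-] (the two diazo nitrogens); 2,2,2-trifluoroethyl trifluoroacetate, O=C(OCC(F)(F)F)C(F)(F)F (trifluoroacetyl group of 14 only)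
Why: Detrifluoroacetylative diazo transfer, a variant of the Regitz reaction: the lithium enolate undergoes Claisen acylation to the activated diketone 14, which accepts the diazo group from the sulfonyl azide and loses the trifluoroacetyl group to the sulfonamide nitrogen. This gives the diazomethyl ketone without diazomethane and with a sulfonyl azide of low shock sensitivity; the benzylic ether protons and silyl ethers are inert to the amide base at −78 °C.

Step 11
Reactants: 15 2-diazo-1-[2-({4-methoxy-3-[(1E)-3-methylbuta-1,3-dien-1-yl]-5-(3-methylbut-2-en-1-yl)phenyl}methoxy)-4,6-bis(triisopropylsilyloxy)phenyl]ethanone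
Product: 16 (2S)-2-{4-methoxy-3-[(1E)-3-methylbuta-1,3-dien-1-yl]-5-(3-methylbut-2-en-1-yl)phenyl}-5,7-bis(triisopropylsilyloxy)-2,3-dihydro-4H-chromen-4-one
Conditions: Rh2(PTTL)4 (1 mol%, antipode giving the (2S) product), 4 Å MS, CH2Cl2, 0 °C, slow addition of 15 at high dilution
Reagents that add atoms: none
Why: Intramolecular dirhodium-carbene C–H insertion of a 2-(benzyloxy)aryl diazomethyl ketone to a chroman-4-one, a known reaction class with enantioselective examples under chiral dirhodium carboxylates. The diazo carbon binds an axial site of the catalyst, dinitrogen leaves, and the electrophilic carbene at C3 inserts into a benzylic C–H bond of the OCH2 group through a three-centre transition state with hydride-transfer character, forming C2–C3 and releasing the catalyst. Ring C closes by 1,6-insertion through a six-membered chair-like transition state comprising C3, C4, C4a, C8a, O1 and C2; the usual five-membered mode is unavailable because the fifth atom is the ether oxygen. The C2 stereocentre is set by the catalyst alone: the wall of phthalimido groups of the tert-leucinate ligands should let the ring B aryl group lie pseudo-equatorial on one face only, so one enantiotopic hydrogen is selected. Site selectivity comes from the substrate: the C2–H bonds are activated by O1 and by ring B, whose para-methoxy group adds hydride-donor character, while the other ortho oxygen bears a bulky silyl group with no C–H bond in reach. Chemoselectivity over oxonium ylide formation at O1 with [1,2]-benzyl shift, over attack at the silyl ether oxygen and over cyclopropanation of the prenyl and diene units rests on the low nucleophilicity of the two aryl ether oxygens, the bulk of the triisopropylsilyl group and slow addition at high dilution, which leaves only intramolecular pathways. Compound 15 is used directly after step 10 and shielded from light.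

Step 12
Reactants: 16 (2S)-2-{4-methoxy-3-[(1E)-3-methylbuta-1,3-dien-1-yl]-5-(3-methylbut-2-en-1-yl)phenyl}-5,7-bis(triisopropylsilyloxy)-2,3-dihydro-4H-chromen-4-one
Product: 17 (2S)-5,7-dihydroxy-2-{4-methoxy-3-[(1E)-3-methylbuta-1,3-dien-1-yl]-5-(3-methylbut-2-en-1-yl)phenyl}-2,3-dihydro-4H-chromen-4-one
Conditions: TBAF (2.5 equiv), AcOH (2.5 equiv), THF, 0 °C
Reagents that add atoms: none
Why: Fluoride cleavage of aryl silyl ethers driven by Si–F bond formation; acetic acid protonates the phenoxides as they form, so ring C should not open by retro-oxa-Michael reaction and C2 keeps its configuration.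

Compound list

1 | 2-methylbut-3-en-2-ol | C=CC(C)(C)O | starting material
2 | tert-butyl 2-methylbut-3-en-2-yl carbonate | C=CC(C)(C)OC(=O)OC(C)(C)C | intermediate
3 | 3-bromo-4-hydroxybenzaldehyde | O=Cc1ccc(O)c(Br)c1 | starting material
4 | 3-bromo-4-[(2-methylbut-3-en-2-yl)oxy]benzaldehyde | O=Cc1ccc(OC(C)(C)C=C)c(Br)c1 | intermediate
5 | 3-bromo-4-hydroxy-5-(3-methylbut-2-en-1-yl)benzaldehyde | O=Cc1cc(Br)c(O)c(CC=C(C)C)c1 | intermediate
6 | 3-bromo-4-methoxy-5-(3-methylbut-2-en-1-yl)benzaldehyde | COc1c(Br)cc(C=O)cc1CC=C(C)C | intermediate
7 | 2-methylbut-1-en-3-yne | C=C(C)C#C | starting material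
8 | 4,4,5,5-tetramethyl-2-[(1E)-3-methylbuta-1,3-dien-1-yl]-1,3,2-dioxaborolane | C=C(C)/C=C/B1OC(C)(C)C(C)(C)O1 | intermediate
9 | 4-methoxy-3-[(1E)-3-methylbuta-1,3-dien-1-yl]-5-(3-methylbut-2-en-1-yl)benzaldehyde | C=C(C)/C=C/c1cc(C=O)cc(CC=C(C)C)c1OC | intermediate
10 | {4-methoxy-3-[(1E)-3-methylbuta-1,3-dien-1-yl]-5-(3-methylbut-2-en-1-yl)phenyl}methanol | C=C(C)/C=C/c1cc(CO)cc(CC=C(C)C)c1OC | intermediate
11 | 1-(2,4,6-trihydroxyphenyl)ethanone | CC(=O)c1c(O)cc(O)cc1O | starting material
12 | 1-[2-hydroxy-4,6-bis(triisopropylsilyloxy)phenyl]ethanone | CC(=O)c1c(O)cc(O[Si](C(C)C)(C(C)C)C(C)C)cc1O[Si](C(C)C)(C(C)C)C(C)C | intermediate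
13 | 1-[2-({4-methoxy-3-[(1E)-3-methylbuta-1,3-dien-1-yl]-5-(3-methylbut-2-en-1-yl)phenyl}methoxy)-4,6-bis(triisopropylsilyloxy)phenyl]ethanone | C=C(C)/C=C/c1cc(COc2cc(O[Si](C(C)C)(C(C)C)C(C)C)cc(O[Si](C(C)C)(C(C)C)C(C)C)c2C(C)=O)cc(CC=C(C)C)c1OC | intermediate
14 | 4,4,4-trifluoro-1-[2-({4-methoxy-3-[(1E)-3-methylbuta-1,3-dien-1-yl]-5-(3-methylbut-2-en-1-yl)phenyl}methoxy)-4,6-bis(triisopropylsilyloxy)phenyl]butane-1,3-dione | C=C(C)/C=C/c1cc(COc2cc(O[Si](C(C)C)(C(C)C)C(C)C)cc(O[Si](C(C)C)(C(C)C)C(C)C)c2C(=O)CC(=O)C(F)(F)F)cc(CC=C(C)C)c1OC | intermediate
15 | 2-diazo-1-[2-({4-methoxy-3-[(1E)-3-methylbuta-1,3-dien-1-yl]-5-(3-methylbut-2-en-1-yl)phenyl}methoxy)-4,6-bis(triisopropylsilyloxy)phenyl]ethanone | C=C(C)/C=C/c1cc(COc2cc(O[Si](C(C)C)(C(C)C)C(C)C)cc(O[Si](C(C)C)(C(C)C)C(C)C)c2C(=O)C=[N+]=[N-])cc(CC=C(C)C)c1OC | intermediate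
16 | (2S)-2-{4-methoxy-3-[(1E)-3-methylbuta-1,3-dien-1-yl]-5-(3-methylbut-2-en-1-yl)phenyl}-5,7-bis(triisopropylsilyloxy)-2,3-dihydro-4H-chromen-4-one | C=C(C)/C=C/c1cc([C@@H]2CC(=O)c3c(O[Si](C(C)C)(C(C)C)C(C)C)cc(O[Si](C(C)C)(C(C)C)C(C)C)cc3O2)cc(CC=C(C)C)c1OC | intermediate
17 | (2S)-5,7-dihydroxy-2-{4-methoxy-3-[(1E)-3-methylbuta-1,3-dien-1-yl]-5-(3-methylbut-2-en-1-yl)phenyl}-2,3-dihydro-4H-chromen-4-one | C=C(C)/C=C/c1cc([C@@H]2CC(=O)c3c(O)cc(O)cc3O2)cc(CC=C(C)C)c1OC | target

Total step count: 12. Longest linear sequence: 10 steps (steps 1, 2, 3, 4, 6, 7, 9, 10, 11, 12).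

Least certain steps

Step 11 (key step). What may go wrong: attack of the carbene on the lone pair of O1 to give an oxonium ylide that rearranges by [1,2]-benzyl shift to a benzofuranone; weak discrimination of the two enantiotopic hydrogens by an acceptor-only carbene with an early transition state; intermolecular cyclopropanation of the diene if dilution is insufficient. Fallback, which avoids carbenes altogether, sets out from 12 and 9 and rejoins the route at 16:
- The dianion of 12 (LiN(SiMe3)2, THF, −78 °C) would be C-acylated with Boc2O to tert-butyl 3-[2-hydroxy-4,6-bis(triisopropylsilyloxy)phenyl]-3-oxopropanoate F1.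
- Knoevenagel condensation of F1 with 9 (piperidine, AcOH, 4 Å MS, toluene, rt) would give the alkylidene β-keto ester F2.
- A quinine- or quinidine-derived bifunctional thiourea, whichever pseudoenantiomer favours 2S, would catalyse a 6-endo oxa-Michael addition of the free phenol to give the tert-butyl (2S)-flavanone-3-carboxylate F3.
- TsOH in toluene at the lowest effective temperature (60–80 °C) would remove the ester as isobutene and CO2 to give 16; the diene is the group to watch in this last operation.

Step 9. What may go wrong: sluggish reaction of the hydrogen-bonded phenol, which leaves the activated benzylic alcohol to alkylate the reduced azodicarboxylate or the electron-rich ring A carbon, and cycloaddition of the azodicarboxylate to the diene. Fallback sets out from 10 and 11 and rejoins at 13: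
- 10 would be converted with CBr4 and PPh3 (CH2Cl2, 0 °C, Appel reaction) into 5-(bromomethyl)-2-methoxy-1-[(1E)-3-methylbuta-1,3-dien-1-yl]-3-(3-methylbut-2-en-1-yl)benzene F4.
- 11 would be silylated once with TIPSCl (1 equiv, imidazole, DMF, 0 °C) to 1-[2,6-dihydroxy-4-(triisopropylsilyloxy)phenyl]ethanone F5.
- Williamson alkylation of F5 with F4 (K2CO3, acetone, rt) should stop at the mono-ether 1-[2-(benzyloxy)-6-hydroxy-4-(triisopropylsilyloxy)phenyl]ethanone carrying the full ring B F6, because the second hydroxyl is then chelated.
- TIPSOTf and 2,6-lutidine (CH2Cl2, 0 °C) would silylate the chelated hydroxyl to give 13.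

Step 10. What may go wrong: incomplete trifluoroacetylation of the enolate of a ketone twisted out of the ring plane by two ortho oxygens, so that diazo transfer has no activated substrate. Fallback sets out from 13 and rejoins at 15:
- The enolate of 13 would be trapped (LiN(SiMe3)2, Me3SiCl, THF, −78 °C) as the trimethylsilyl enol ether F7.
- F7 would be brominated with NBS (THF, −78 °C), where it is by far the most nucleophilic alkene, to the α-bromo ketone F8.
- F8 would be treated with N,N'-ditosylhydrazine and DBU (THF, 0 °C); N-alkylation followed by two eliminations of sulfinate would give 15.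

Step 2. What may go wrong: re-ionisation of the tertiary allyl aryl ether by the palladium catalyst, since the electron-poor phenoxide is a good leaving group, with drift to the linear prenyl ether that cannot give the C-prenyl product on heating. Fallback sets out from 3 and rejoins at 4:
- 3 would be alkylated with 3-chloro-3-methylbut-1-yne (CuCl2·2H2O cat., DBU, MeCN, 0 °C) to 3-bromo-4-[(2-methylbut-3-yn-2-yl)oxy]benzaldehyde F9.
- The alkyne of F9 would be semi-hydrogenated (H2, Pd/CaCO3 poisoned with Pb(OAc)2, quinoline, EtOAc, rt) to give 4.

## Further compounds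

F1 | step 11 | tert-butyl 3-[2-hydroxy-4,6-bis(triisopropylsilyloxy)phenyl]-3-oxopropanoate | CC(C)(C)OC(=O)CC(=O)c1c(O)cc(O[Si](C(C)C)(C(C)C)C(C)C)cc1O[Si](C(C)C)(C(C)C)C(C)C
F2 | step 11 | tert-butyl 2-[2-hydroxy-4,6-bis(triisopropylsilyloxy)benzoyl]-3-{4-methoxy-3-[(1E)-3-methylbuta-1,3-dien-1-yl]-5-(3-methylbut-2-en-1-yl)phenyl}prop-2-enoate (geometry of the new alkene not defined) | C=C(C)/C=C/c1cc(C=C(C(=O)OC(C)(C)C)C(=O)c2c(O)cc(O[Si](C(C)C)(C(C)C)C(C)C)cc2O[Si](C(C)C)(C(C)C)C(C)C)cc(CC=C(C)C)c1OC
F3 | step 11 | tert-butyl (2S)-2-{4-methoxy-3-[(1E)-3-methylbuta-1,3-dien-1-yl]-5-(3-methylbut-2-en-1-yl)phenyl}-4-oxo-5,7-bis(triisopropylsilyloxy)-3,4-dihydro-2H-chromene-3-carboxylate (C3 epimerisable) | C=C(C)/C=C/c1cc([C@@H]2C(C(=O)OC(C)(C)C)C(=O)c3c(O[Si](C(C)C)(C(C)C)C(C)C)cc(O[Si](C(C)C)(C(C)C)C(C)C)cc3O2)cc(CC=C(C)C)c1OC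
F4 | step 9 | 5-(bromomethyl)-2-methoxy-1-[(1E)-3-methylbuta-1,3-dien-1-yl]-3-(3-methylbut-2-en-1-yl)benzene | C=C(C)/C=C/c1cc(CBr)cc(CC=C(C)C)c1OC
F5 | step 9 | 1-[2,6-dihydroxy-4-(triisopropylsilyloxy)phenyl]ethanone | CC(=O)c1c(O)cc(O[Si](C(C)C)(C(C)C)C(C)C)cc1O
F6 | step 9 | 1-[2-hydroxy-6-({4-methoxy-3-[(1E)-3-methylbuta-1,3-dien-1-yl]-5-(3-methylbut-2-en-1-yl)phenyl}methoxy)-4-(triisopropylsilyloxy)phenyl]ethanone | C=C(C)/C=C/c1cc(COc2cc(O[Si](C(C)C)(C(C)C)C(C)C)cc(O)c2C(C)=O)cc(CC=C(C)C)c1OC
F7 | step 10 | trimethylsilyl enol ether of 13: {1-[2-({4-methoxy-3-[(1E)-3-methylbuta-1,3-dien-1-yl]-5-(3-methylbut-2-en-1-yl)phenyl}methoxy)-4,6-bis(triisopropylsilyloxy)phenyl]ethenyl}oxy(trimethyl)silane | C=C(C)/C=C/c1cc(COc2cc(O[Si](C(C)C)(C(C)C)C(C)C)cc(O[Si](C(C)C)(C(C)C)C(C)C)c2C(=C)O[Si](C)(C)C)cc(CC=C(C)C)c1OC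
F8 | step 10 | 2-bromo-1-[2-({4-methoxy-3-[(1E)-3-methylbuta-1,3-dien-1-yl]-5-(3-methylbut-2-en-1-yl)phenyl}methoxy)-4,6-bis(triisopropylsilyloxy)phenyl]ethanone | C=C(C)/C=C/c1cc(COc2cc(O[Si](C(C)C)(C(C)C)C(C)C)cc(O[Si](C(C)C)(C(C)C)C(C)C)c2C(=O)CBr)cc(CC=C(C)C)c1OC
F9 | step 2 | 3-bromo-4-[(2-methylbut-3-yn-2-yl)oxy]benzaldehyde | O=Cc1ccc(OC(C)(C)C#C)c(Br)c1
A1 | alternative 1 | (2R)-2-[2-formyl-3,5-bis(prop-2-en-1-yloxy)phenoxy]-2-{4-methoxy-3-[(1E)-3-methylbuta-1,3-dien-1-yl]-5-(3-methylbut-2-en-1-yl)phenyl}ethyl 4-methylbenzenesulfonate | C=C(C)/C=C/c1cc([C@H](COS(=O)(=O)c2ccc(C)cc2)Oc2cc(OCC=C)cc(OCC=C)c2C=O)cc(CC=C(C)C)c1OC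
A2 | alternative 1 | (2S)-2-{4-methoxy-3-[(1E)-3-methylbuta-1,3-dien-1-yl]-5-(3-methylbut-2-en-1-yl)phenyl}-5,7-bis(prop-2-en-1-yloxy)-2,3-dihydro-4H-chromen-4-one | C=C(C)/C=C/c1cc([C@@H]2CC(=O)c3c(OCC=C)cc(OCC=C)cc3O2)cc(CC=C(C)C)c1OC
A3 | alternative 2 | (3S)-3-[3,5-bis(prop-2-en-1-yloxy)phenoxy]-3-[3-bromo-4-methoxy-5-(3-methylbut-2-en-1-yl)phenyl]propanoic acid | COc1c(Br)cc([C@H](CC(=O)O)Oc2cc(OCC=C)cc(OCC=C)c2)cc1CC=C(C)C
A4 | alternative 2 | (3S)-3-[3,5-bis(prop-2-en-1-yloxy)phenoxy]-3-[3-bromo-4-methoxy-5-(3-methylbut-2-en-1-yl)phenyl]propanoyl chloride | COc1c(Br)cc([C@H](CC(=O)Cl)Oc2cc(OCC=C)cc(OCC=C)c2)cc1CC=C(C)C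
A5 | alternative 2 | (2S)-2-[3-bromo-4-methoxy-5-(3-methylbut-2-en-1-yl)phenyl]-5,7-bis(prop-2-en-1-yloxy)-2,3-dihydro-4H-chromen-4-one | COc1c(Br)cc([C@@H]2CC(=O)c3c(OCC=C)cc(OCC=C)cc3O2)cc1CC=C(C)C
A6 | alternative 3 | 2-[(1S,3S)-1,3-dihydroxy-3-{4-methoxy-3-[(1E)-3-methylbuta-1,3-dien-1-yl]-5-(3-methylbut-2-en-1-yl)phenyl}propyl]-3,5-bis(methoxymethoxy)phenyl trifluoromethanesulfonate | C=C(C)/C=C/c1cc([C@@H](O)C[C@H](O)c2c(OCOC)cc(OCOC)cc2OS(=O)(=O)C(F)(F)F)cc(CC=C(C)C)c1OC
A7 | alternative 3 | (2S,4S)-2-{4-methoxy-3-[(1E)-3-methylbuta-1,3-dien-1-yl]-5-(3-methylbut-2-en-1-yl)phenyl}-5,7-bis(methoxymethoxy)-3,4-dihydro-2H-chromen-4-ol | C=C(C)/C=C/c1cc([C@@H]2C[C@H](O)c3c(OCOC)cc(OCOC)cc3O2)cc(CC=C(C)C)c1OC
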